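The route rests on telling two prenyl-type groups apart by carrying the C3a substituent as an allyl group until the end. At the oxidation stage the only electron-rich trisubstituted alkene is then C2''=C3'' of the C7 side chain on ring B. One catalytic dioxirane epoxidation forms both C–O bonds of the oxirane and the C2'' stereocentre, and should leave the monosubstituted C3a allyl alkene and the carbonyl-conjugated ring-B alkenes untouched. Its precursor is the fully assembled bicyclic acyl trione with free enol and tertiary alcohol, built from a chiral-pool lactone ester and a diketone dianion. Cross-metathesis then turns allyl into prenyl.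

Key step: step 7

Remark: the enolised triketone is drawn throughout as the 4-hydroxy-6-oxo tautomer; side-chain atoms are C1'–C3' on C3a and C1''–C3'' on C7.

Step 1
Reactants: 1 methyl (2S)-oxirane-2-carboxylate
Product: 2 2-[(2S)-oxiran-2-yl]propan-2-ol
Conditions: MeMgCl (2.1 equiv), THF, −78 → −40 °C; aq. NH4Cl
Reagents that add atoms: methylmagnesium chloride MeMgCl, SMILES C[Mg]Cl
Why: Double Grignard addition to the ester at low temperature, where the oxirane should not be opened; no bond to the stereocentre is touched, so it stays (S).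

Step 2
Reactants: 2 2-[(2S)-oxiran-2-yl]propan-2-ol; 3 dimethyl malonate
Product: 5 methyl (5S)-5-(2-hydroxypropan-2-yl)-2-oxooxolane-3-carboxylate (both C3 epimers), via dihydroxy malonate 4 (not isolated)
Conditions: 3 (1.5 equiv), NaOMe (1.5 equiv), MeOH, 0 → 60 °C; AcOH
Reagents that add atoms: none
Why: The malonate anion opens the oxirane by SN2 at the unsubstituted CH2 and the secondary alkoxide closes the γ-lactone on one ester (5-exo-trig), the classical malonate–epoxide butanolide synthesis; the C–O bond at the stereocentre is not broken, so C5 stays (S).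

Step 3
Reactants: 5 methyl (5S)-5-(2-hydroxypropan-2-yl)-2-oxooxolane-3-carboxylate
Product: 6 methyl (5S)-2-oxo-5-[2-(triethylsilyloxy)propan-2-yl]oxolane-3-carboxylate (both C3 epimers)
Conditions: Et3SiOTf (1.2 equiv), 2,6-lutidine, CH2Cl2, −78 → 0 °C
Reagents that add atoms: triethylsilyl trifluoromethanesulfonate, SMILES CC[Si](CC)(CC)OS(=O)(=O)C(F)(F)F
Why: Silyl triflate with a hindered pyridine base is the standard silylation of a tertiary alcohol; the ether removes the acidic OH before the carbanion steps and makes the C5 substituent bulkier for step 4.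

Step 4
Reactants: 6 methyl (5S)-2-oxo-5-[2-(triethylsilyloxy)propan-2-yl]oxolane-3-carboxylate; 7 allyl bromide
Product: 8 methyl (3R,5S)-2-oxo-3-(prop-2-en-1-yl)-5-[2-(triethylsilyloxy)propan-2-yl]oxolane-3-carboxylate
Conditions: NaH (1.05 equiv), THF, 0 °C; 7, 0 °C → rt
Reagents that add atoms: none
Why: SN2 C-alkylation of the planar malonate-type lactone enolate should occur on the face anti to the bulky C5 group, which sets the quaternary centre with allyl trans to that group (3R), the usual sense for 5-substituted 3-alkoxycarbonyl butanolide enolates.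

Step 5
Reactants: 9 6-methylhept-5-en-2-one; 10 2-methylpropanoyl chloride
Product: 11 2,9-dimethyldec-8-ene-3,5-dione
Conditions: 9 (2 equiv), LiN(SiMe3)2 (2.1 equiv), THF, −78 °C; 10 (1 equiv), −78 → 0 °C; aq. NH4Cl
Reagents that add atoms: none
Why: The kinetic lithium enolate forms at the methyl group and is C-acylated by the acid chloride, the second enolate equivalent deprotonating the diketone as it forms (crossed Claisen-type acylation of a ketone enolate).

Step 6
Reactants: 11 2,9-dimethyldec-8-ene-3,5-dione; 8 methyl (3R,5S)-2-oxo-3-(prop-2-en-1-yl)-5-[2-(triethylsilyloxy)propan-2-yl]oxolane-3-carboxylate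
Product: 15 (2S,3aR)-4-hydroxy-2-(2-hydroxypropan-2-yl)-7-(3-methylbut-2-en-1-yl)-5-(2-methylpropanoyl)-3a-(prop-2-en-1-yl)-3,3a-dihydro-1-benzofuran-6(2H)-one, via open-chain triketo ester 12 (not isolated), via monocyclic acyl trione 13 (not isolated), via silyl ether of the bicyclic core 14 (not isolated)
Conditions: 11 (1.3 equiv), LiN(iPr)2 (2.7 equiv), THF, −78 → 0 °C; 8, −78 → −20 °C; KOtBu (2 equiv), 0 → 40 °C; then 1 M HCl, THF, rt
Reagents that add atoms: none
Why: The terminal carbanion of the diketone dianion (formed at the CH2, not at the isopropyl methine) acylates at the lactone carbonyl, which is more electrophilic than the methyl ester and has no α-hydrogen (Claisen), the central diketone carbon then closes ring B on the ester as its potassium enolate (Dieckmann-type C-acylation driven by the acidity of the triacylmethane), and acid closes ring A by 5-exo addition of the C2 hydroxyl to the vinylogous-acid carbon C7a with loss of water while it removes the silyl group; no bond to C2 or C3a is broken, so both keep their configuration.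

Step 7
Reactants: 15 (2S,3aR)-4-hydroxy-2-(2-hydroxypropan-2-yl)-7-(3-methylbut-2-en-1-yl)-5-(2-methylpropanoyl)-3a-(prop-2-en-1-yl)-3,3a-dihydro-1-benzofuran-6(2H)-one
Product: 16 (2S,3aR)-7-{[(2R)-3,3-dimethyloxiran-2-yl]methyl}-4-hydroxy-2-(2-hydroxypropan-2-yl)-5-(2-methylpropanoyl)-3a-(prop-2-en-1-yl)-3,3a-dihydro-1-benzofuran-6(2H)-one
Conditions: 1,2:4,5-di-O-isopropylidene-β-D-erythro-2,3-hexodiulo-2,6-pyranose (0.5 equiv), KHSO5 (as 2KHSO5·KHSO4·K2SO4, 1.4 equiv) and K2CO3 added in parallel, Bu4NHSO4 (cat.), Na2B4O7 buffer, MeCN–CH2(OMe)2–H2O, −5 → 0 °C; then NaH2PO4 to pH 6, 0 °C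
Reagents that add atoms: potassium peroxymonosulfate KHSO5, SMILES [K+].[O-]S(=O)(=O)OO
Why: KHSO5 converts the ketone catalyst into a chiral dioxirane, which transfers one oxygen atom to the C2''=C3'' alkene through a spiro transition state, so both C–O bonds form in one concerted step. The closest known reaction type is the Shi epoxidation of trisubstituted R–CH2–CH=CMe2 alkenes such as the terminal alkene of geranyl and farnesyl derivatives. The oxirane closes by this concerted [2+1] oxygen-atom transfer, not by a stepwise ring closure. The C2'' stereocentre is set by the catalyst: the D-fructose-derived ketone delivers oxygen to the face that gives (R) at the CH carbon of such alkenes, and the remote C2 and C3a centres should have little influence. The step needs site selectivity among four C=C units and the enolised triketone: the electrophilic dioxirane prefers the only electron-rich trisubstituted alkene, the monosubstituted C3a allyl alkene reacts far more slowly, and the C4=C5 and C7=C7a alkenes are deactivated by conjugation to carbonyl groups. At the buffered pH the triketone is present as its potassium enolate, whose charge is spread over three carbonyl groups, which should make it a poor nucleophile towards both the dioxirane and the new oxirane, and the cold work-up at pH 6 avoids acid-promoted 5-exo opening by the C6 oxygen.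

Step 8
Reactants: 16 (2S,3aR)-7-{[(2R)-3,3-dimethyloxiran-2-yl]methyl}-4-hydroxy-2-(2-hydroxypropan-2-yl)-5-(2-methylpropanoyl)-3a-(prop-2-en-1-yl)-3,3a-dihydro-1-benzofuran-6(2H)-one; 17 2-methylbut-2-ene
Product: 18 (2S,3aR)-7-{[(2R)-3,3-dimethyloxiran-2-yl]methyl}-4-hydroxy-2-(2-hydroxypropan-2-yl)-3a-(3-methylbut-2-en-1-yl)-5-(2-methylpropanoyl)-3,3a-dihydro-1-benzofuran-6(2H)-one
Conditions: 17 (excess, co-solvent), second-generation Grubbs catalyst RuCl2(=CHPh)(H2IMes)(PCy3) (5 mol %), CH2Cl2, rt
Reagents that add atoms: none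
Why: Olefin cross-metathesis of the monosubstituted allyl alkene with excess 2-methylbut-2-ene transfers the isopropylidene unit and releases propene; the oxirane, the tetrasubstituted ring alkenes and all three stereocentres are not involved, and with the C7 side chain already an oxirane no ring-closing partner is left for the allyl group.

Compound list
1 | methyl (2S)-oxirane-2-carboxylate | COC(=O)[C@@H]1CO1 | starting material
2 | 2-[(2S)-oxiran-2-yl]propan-2-ol | CC(C)(O)[C@@H]1CO1 | intermediate
3 | dimethyl malonate | COC(=O)CC(=O)OC | starting material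
4 | dimethyl 2-[(2S)-2,3-dihydroxy-3-methylbutyl]propanedioate | COC(=O)C(C[C@H](O)C(C)(C)O)C(=O)OC | intermediate
5 | methyl (5S)-5-(2-hydroxypropan-2-yl)-2-oxooxolane-3-carboxylate (both C3 epimers) | COC(=O)C1C[C@@H](C(C)(C)O)OC1=O | intermediate
6 | methyl (5S)-2-oxo-5-[2-(triethylsilyloxy)propan-2-yl]oxolane-3-carboxylate (both C3 epimers) | COC(=O)C1C[C@@H](C(C)(C)O[Si](CC)(CC)CC)OC1=O | intermediate
7 | allyl bromide | C=CCBr | starting material
8 | methyl (3R,5S)-2-oxo-3-(prop-2-en-1-yl)-5-[2-(triethylsilyloxy)propan-2-yl]oxolane-3-carboxylate | C=CC[C@]1(C(=O)OC)C[C@@H](C(C)(C)O[Si](CC)(CC)CC)OC1=O | intermediate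
9 | 6-methylhept-5-en-2-one | CC(=O)CCC=C(C)C | starting material
10 | 2-methylpropanoyl chloride | CC(C)C(Cl)=O | starting material
11 | 2,9-dimethyldec-8-ene-3,5-dione | CC(C)C(=O)CC(=O)CCC=C(C)C | intermediate
12 | methyl (2S)-2-[(2S)-2-hydroxy-3-methyl-3-(triethylsilyloxy)butyl]-8-methyl-4-(3-methylbut-2-en-1-yl)-3,5,7-trioxo-2-(prop-2-en-1-yl)nonanoate (C4 epimers) | C=CC[C@@](C[C@H](O)C(C)(C)O[Si](CC)(CC)CC)(C(=O)OC)C(=O)C(CC=C(C)C)C(=O)CC(=O)C(C)C | intermediate
13 | (6R)-5-hydroxy-6-[(2S)-2-hydroxy-3-methyl-3-(triethylsilyloxy)butyl]-2-(3-methylbut-2-en-1-yl)-4-(2-methylpropanoyl)-6-(prop-2-en-1-yl)cyclohex-4-ene-1,3-dione (C2 epimers, one tautomer) | C=CC[C@]1(C[C@H](O)C(C)(C)O[Si](CC)(CC)CC)C(=O)C(CC=C(C)C)C(=O)C(C(=O)C(C)C)=C1O | intermediate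
14 | (2S,3aR)-4-hydroxy-7-(3-methylbut-2-en-1-yl)-5-(2-methylpropanoyl)-3a-(prop-2-en-1-yl)-2-[2-(triethylsilyloxy)propan-2-yl]-3,3a-dihydro-1-benzofuran-6(2H)-one | C=CC[C@]12C[C@@H](C(C)(C)O[Si](CC)(CC)CC)OC1=C(CC=C(C)C)C(=O)C(C(=O)C(C)C)=C2O | intermediate
15 | (2S,3aR)-4-hydroxy-2-(2-hydroxypropan-2-yl)-7-(3-methylbut-2-en-1-yl)-5-(2-methylpropanoyl)-3a-(prop-2-en-1-yl)-3,3a-dihydro-1-benzofuran-6(2H)-one | C=CC[C@]12C[C@@H](C(C)(C)O)OC1=C(CC=C(C)C)C(=O)C(C(=O)C(C)C)=C2O | intermediate
16 | (2S,3aR)-7-{[(2R)-3,3-dimethyloxiran-2-yl]methyl}-4-hydroxy-2-(2-hydroxypropan-2-yl)-5-(2-methylpropanoyl)-3a-(prop-2-en-1-yl)-3,3a-dihydro-1-benzofuran-6(2H)-one | C=CC[C@]12C[C@@H](C(C)(C)O)OC1=C(C[C@H]1OC1(C)C)C(=O)C(C(=O)C(C)C)=C2O | intermediate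
17 | 2-methylbut-2-ene | CC=C(C)C | starting material
18 | (2S,3aR)-7-{[(2R)-3,3-dimethyloxiran-2-yl]methyl}-4-hydroxy-2-(2-hydroxypropan-2-yl)-3a-(3-methylbut-2-en-1-yl)-5-(2-methylpropanoyl)-3,3a-dihydro-1-benzofuran-6(2H)-one | CC(C)=CC[C@]12C[C@@H](C(C)(C)O)OC1=C(C[C@H]1OC1(C)C)C(=O)C(C(=O)C(C)C)=C2O | target

Total steps: 8. Longest linear sequence: 7 (steps 1, 2, 3, 4, 6, 7 and 8; step 5 makes the second fragment).

Steps most likely to fail

Step 6. The dianion may attack the ester instead of the lactone carbonyl, ring B may not close in the polyanion medium, or the hydroxyl may close onto C4 instead of C7a in the acid stage. The fallback secures ring A first. Setting out from 8 and 11, the dianion of 11 (LiN(iPr)2, THF, −78 °C) is added to 8, and the cold lactol adduct is quenched with acetic acid and dehydrated with pyridinium p-toluenesulfonate in CH2Cl2. This should give the 2-alkylidene oxolane keto ester methyl (3S,5S)-2-(2,9-dimethyl-3,5-dioxodec-8-en-6-ylidene)-3-(prop-2-en-1-yl)-5-[2-(triethylsilyloxy)propan-2-yl]oxolane-3-carboxylate F1, in which the O1–C7a enol ether is already fixed. Dieckmann closure of F1 with KOtBu in THF then gives 14, where the route is rejoined; the acid treatment of step 6 converts 14 into 15.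

Step 7. The alkaline dioxirane medium may oxidise the enolate at C5, let the C6 oxygen open the oxirane, or give poor facial selectivity at C2''. The fallback gives up catalyst control. Setting out from 15, dimethyldioxirane in acetone at −20 °C (neutral medium, triketone as its hydrogen-bonded enol) should epoxidise the same alkene without face preference. It would give 16 together with its C2'' epimer (2S,3aR)-7-{[(2S)-3,3-dimethyloxiran-2-yl]methyl}-4-hydroxy-2-(2-hydroxypropan-2-yl)-5-(2-methylpropanoyl)-3a-(prop-2-en-1-yl)-3,3a-dihydro-1-benzofuran-6(2H)-one F2. The two are diastereomers and would be separated by preparative HPLC on a neutral phase; 16 rejoins the route, at the cost of half the material.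

Step 4. Facial discrimination of the lactone enolate by the C5 group across the ring may be insufficient, giving both configurations at the quaternary centre. The fallback replaces the SN2 alkylation by a palladium-catalysed allylic alkylation. Setting out from 6, allyl methyl carbonate, Pd2(dba)3 and the C2-symmetric bis(2-diphenylphosphinobenzamide) ligand of trans-cyclohexane-1,2-diamine in CH2Cl2 at room temperature should give 8 directly under neutral conditions. Both ligand enantiomers would be screened and the one that reinforces the substrate bias used; no new compound is made (F0).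

Further compounds
F1 | step 6 | methyl (3S,5S)-2-(2,9-dimethyl-3,5-dioxodec-8-en-6-ylidene)-3-(prop-2-en-1-yl)-5-[2-(triethylsilyloxy)propan-2-yl]oxolane-3-carboxylate | C=CC[C@]1(C(=O)OC)C[C@@H](C(C)(C)O[Si](CC)(CC)CC)OC1=C(CC=C(C)C)C(=O)CC(=O)C(C)C
F2 | step 7 | (2S,3aR)-7-{[(2S)-3,3-dimethyloxiran-2-yl]methyl}-4-hydroxy-2-(2-hydroxypropan-2-yl)-5-(2-methylpropanoyl)-3a-(prop-2-en-1-yl)-3,3a-dihydro-1-benzofuran-6(2H)-one | C=CC[C@]12C[C@@H](C(C)(C)O)OC1=C(C[C@@H]1OC1(C)C)C(=O)C(C(=O)C(C)C)=C2O
F0 | step 4 | none | none
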